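The 20-membered ring is opened at the diaryl ether bond between O-4 of the catechol ring C (the oxygen para to its ethano bridge) and C-3 of the meta-phenylene ring D. A copper-catalysed intramolecular Ullmann etherification closes this bond and the macrocycle in one operation. It exploits the catechol: O-3 is masked as a benzyl ether, so only the O-4 phenoxide can attack, and the unhindered bromide at C-3 of ring D fixes the carbon site. The precursor is an acyclic bromo phenol in which the ring A–O–ring B ether and both CH2CH2 bridges are already in place, built by Wittig, SNAr and Wittig reactions followed by diimide reduction.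

Key step: step 7

Ring labels: A = methoxy-bearing ring, B = para-phenylene ring, C = hydroxyl-bearing catechol-type ring, D = meta-phenylene ring.

Remark on the chemistry: the target has no stereocentre and the 20-membered ring is assumed to be conformationally mobile, so it is achiral and no stereocontrol is needed. The stilbene intermediates are carried as E/Z mixtures because both double bonds are saturated in step 6. Compounds 2 and 7 are assumed to be purchasable.

Step 1
Reactants: 1 isovanillin (3-hydroxy-4-methoxybenzaldehyde); 2 (3-bromobenzyl)triphenylphosphonium bromide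
Product: 4 5-[2-(3-bromophenyl)ethenyl]-2-methoxyphenol (E/Z mixture), via phosphonium ylide 3 (not isolated)
Conditions: KOtBu (2.4 equiv), THF, 0 °C to rt; aq. NH4Cl
Reagents that add atoms: none
Why: Wittig olefination in which the semi-stabilised ylide 3 adds to the aldehyde of 1, whose meta-phenoxide (formed by the extra equivalent of base) is not conjugated to the carbonyl and so should not deactivate it.

Step 2
Reactants: 4 5-[2-(3-bromophenyl)ethenyl]-2-methoxyphenol; 5 4-fluorobenzaldehyde
Product: 6 4-{5-[2-(3-bromophenyl)ethenyl]-2-methoxyphenoxy}benzaldehyde (E/Z mixture)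
Conditions: K2CO3, DMF, 120 °C
Reagents that add atoms: none
Why: Nucleophilic aromatic substitution (SNAr) in which the phenoxide of 4 displaces fluoride para to the activating formyl group through a Meisenheimer intermediate, while the unactivated aryl bromide is inert.

Step 3
Reactants: 7 3-(benzyloxy)-4-hydroxybenzaldehyde
Product: 8 2-(benzyloxy)-4-(hydroxymethyl)phenol
Conditions: NaBH4, MeOH, 0 °C
Reagents that add atoms: none
Why: Borohydride reduction of an aryl aldehyde to the benzylic alcohol, which leaves the phenol and the benzyl ether untouched.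

Step 4
Reactants: 8 2-(benzyloxy)-4-(hydroxymethyl)phenol
Product: 9 [3-(benzyloxy)-4-hydroxybenzyl]triphenylphosphonium bromide
Conditions: PPh3·HBr, MeCN, reflux
Reagents that add atoms: triphenylphosphine hydrobromide, [Br-].[PH+](c1ccccc1)(c1ccccc1)c1ccccc1
Why: Direct phosphonium salt formation from an electron-rich para-hydroxybenzylic alcohol, by acid-promoted ionisation to a quinone-methide-like benzylic cation and capture by triphenylphosphine, as known for vanillyl-type alcohols.

Step 5
Reactants: 6 4-{5-[2-(3-bromophenyl)ethenyl]-2-methoxyphenoxy}benzaldehyde; 9 [3-(benzyloxy)-4-hydroxybenzyl]triphenylphosphonium bromide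
Product: 11 2-(benzyloxy)-4-[2-(4-{5-[2-(3-bromophenyl)ethenyl]-2-methoxyphenoxy}phenyl)ethenyl]phenol (mixture of alkene isomers), via phenoxide ylide 10 (not isolated)
Conditions: NaHMDS (2.5 equiv), THF, −20 °C to rt; aq. NH4Cl
Reagents that add atoms: none
Why: Wittig olefination with the phenoxide-ylide 10 generated by two equivalents of base, as practised with unprotected hydroxybenzylphosphonium salts; the aryl bromide and the first stilbene are inert to it.

Step 6
Reactants: 11 2-(benzyloxy)-4-[2-(4-{5-[2-(3-bromophenyl)ethenyl]-2-methoxyphenoxy}phenyl)ethenyl]phenol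
Product: 12 2-(benzyloxy)-4-[2-(4-{5-[2-(3-bromophenyl)ethyl]-2-methoxyphenoxy}phenyl)ethyl]phenol
Conditions: TsNHNH2 (excess, in portions), NaOAc, DME–H2O, reflux
Reagents that add atoms: none
Why: Diimide reduction, with diimide generated in situ from tosylhydrazide and acetate, saturates both stilbene double bonds by concerted syn hydrogen transfer without hydrogenolysis of the aryl bromide or the benzyl ether.

Step 7
Reactants: 12 2-(benzyloxy)-4-[2-(4-{5-[2-(3-bromophenyl)ethyl]-2-methoxyphenoxy}phenyl)ethyl]phenol
Product: 13 O-benzylpakyonol (the 20-membered macrocycle of the target with the ring C hydroxyl as its benzyl ether)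
Conditions: CuI (30 mol %), N,N-dimethylglycine·HCl (90 mol %), Cs2CO3 (3 equiv), 1,4-dioxane, 100 °C, syringe-pump addition of 12 to about 2 mM final concentration
Reagents that add atoms: none
Why: The caesium phenoxide at O-4 of ring C binds the dimethylglycine-ligated Cu(I), the C–Br bond at C-3 of ring D adds oxidatively to give an aryl–Cu(III) aryloxide, and reductive elimination forms the O–C(aryl) bond and returns Cu(I). The closest known reaction type is the ligand-accelerated intramolecular Ullmann diaryl ether macrocyclisation of bromo phenols, as used for combretastatin D-type and cyclic diarylheptanoid macrocycles. One ring closes, the 20-membered macrocycle, by end-to-end ipso substitution of bromide at an sp2 carbon, a macrocyclisation outside the small-ring Baldwin classes. No stereocentre is formed. The step needs O-4 over O-3 selectivity, secured by the benzyl ether on O-3 that leaves a single phenol, and cyclisation over oligomerisation, secured by pseudo-high dilution together with the two flexible CH2CH2 bridges and the preformed A–O–B ether turn that let the phenoxide reach the unhindered meta bromide.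

Step 8
Reactants: 13 O-benzylpakyonol
Product: 14 pakyonol
Conditions: H2 (1 atm), 10% Pd/C, EtOAc–MeOH, rt
Reagents that add atoms: none
Why: Catalytic hydrogenolysis of the benzyl aryl ether releases the ring C phenol, while the methyl ether, both diaryl ethers and the arenes are stable under these conditions.

Compound list
1 | isovanillin (3-hydroxy-4-methoxybenzaldehyde) | COc1ccc(C=O)cc1O | starting material
2 | (3-bromobenzyl)triphenylphosphonium bromide | [Br-].Brc1cccc(C[P+](c2ccccc2)(c2ccccc2)c2ccccc2)c1 | starting material
3 | (3-bromobenzylidene)triphenylphosphorane (ylide, not isolated) | Brc1cccc(C=P(c2ccccc2)(c2ccccc2)c2ccccc2)c1 | intermediate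
4 | 5-[2-(3-bromophenyl)ethenyl]-2-methoxyphenol (E/Z mixture) | COc1ccc(C=Cc2cccc(Br)c2)cc1O | intermediate
5 | 4-fluorobenzaldehyde | O=Cc1ccc(F)cc1 | starting material
6 | 4-{5-[2-(3-bromophenyl)ethenyl]-2-methoxyphenoxy}benzaldehyde (E/Z mixture) | COc1ccc(C=Cc2cccc(Br)c2)cc1Oc1ccc(C=O)cc1 | intermediate
7 | 3-(benzyloxy)-4-hydroxybenzaldehyde | O=Cc1ccc(O)c(OCc2ccccc2)c1 | starting material
8 | 2-(benzyloxy)-4-(hydroxymethyl)phenol | OCc1ccc(O)c(OCc2ccccc2)c1 | intermediate
9 | [3-(benzyloxy)-4-hydroxybenzyl]triphenylphosphonium bromide | [Br-].Oc1ccc(C[P+](c2ccccc2)(c2ccccc2)c2ccccc2)cc1OCc1ccccc1 | intermediate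
10 | sodium 2-(benzyloxy)-4-[(triphenylphosphoranylidene)methyl]phenolate (phenoxide ylide, not isolated) | [Na+].[O-]c1ccc(C=P(c2ccccc2)(c2ccccc2)c2ccccc2)cc1OCc1ccccc1 | intermediate
11 | 2-(benzyloxy)-4-[2-(4-{5-[2-(3-bromophenyl)ethenyl]-2-methoxyphenoxy}phenyl)ethenyl]phenol (mixture of alkene isomers) | COc1ccc(C=Cc2cccc(Br)c2)cc1Oc1ccc(C=Cc2ccc(O)c(OCc3ccccc3)c2)cc1 | intermediate
12 | 2-(benzyloxy)-4-[2-(4-{5-[2-(3-bromophenyl)ethyl]-2-methoxyphenoxy}phenyl)ethyl]phenol | COc1ccc(CCc2cccc(Br)c2)cc1Oc1ccc(CCc2ccc(O)c(OCc3ccccc3)c2)cc1 | intermediate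
13 | O-benzylpakyonol (macrocycle, ring C hydroxyl as benzyl ether) | COc1ccc2cc1Oc1ccc(cc1)CCc1ccc(c(OCc3ccccc3)c1)Oc1cccc(c1)CC2 | intermediate
14 | pakyonol | COc1ccc2cc1Oc1ccc(cc1)CCc1ccc(c(O)c1)Oc1cccc(c1)CC2 | target

Total step count: 8.
Longest linear sequence: 6 steps (steps 1, 2, 5, 6, 7, 8; the branch through steps 3 and 4 is equally long).

Steps most likely to fail

Step 7. Intermolecular coupling may compete with ring closure and give oligomers, and slow oxidative addition of the unactivated bromide at high dilution may allow reductive loss of bromine. The fallback sets out from 12 and changes the coupling manifold to an oxidative room-temperature etherification. Palladium-catalysed borylation with tetrahydroxydiboron (XPhos Pd G2, KOAc, EtOH, 80 °C) should give {3-[2-(3-{4-[2-(3-benzyloxy-4-hydroxyphenyl)ethyl]phenoxy}-4-methoxyphenyl)ethyl]phenyl}boronic acid F1. Chan–Lam–Evans macrocyclisation (Cu(OAc)2, Et3N, 4 Å molecular sieves, CH2Cl2, air, rt, about 1 mM) should then form the same O–C bond and return to the route at 13.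

Step 5. Ylide formation from the phenoxide-bearing phosphonium salt may be incomplete, or the phenoxide–phosphonium betaine may fragment with loss of triphenylphosphine and polymerise. The fallback sets out from 6 and 7 and reverses the polarity of the olefination so that no phenoxide sits on the ylide. Aldehyde 6 is reduced (NaBH4, MeOH) to (4-{5-[2-(3-bromophenyl)ethenyl]-2-methoxyphenoxy}phenyl)methanol F2 and converted (PPh3·HBr, MeCN, reflux) into (4-{5-[2-(3-bromophenyl)ethenyl]-2-methoxyphenoxy}benzyl)triphenylphosphonium bromide F3. Aldehyde 7 is silylated (TBSCl, imidazole, DMF) to 3-(benzyloxy)-4-[(tert-butyldimethylsilyl)oxy]benzaldehyde F4. Wittig reaction of F3 with F4 (NaHMDS, THF) should give tert-butyl{2-(benzyloxy)-4-[2-(4-{5-[2-(3-bromophenyl)ethenyl]-2-methoxyphenoxy}phenyl)ethenyl]phenoxy}dimethylsilane F5, and desilylation (TBAF, THF, 0 °C) returns to the route at 11.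

Step 1. Deprotonation of the phenol on the aldehyde partner may cause precipitation of the phenoxide and incomplete olefination. The fallback sets out from 1 and forms the diaryl ether before the olefination, with the second aldehyde masked as a nitrile. SNAr of 1 with 4-fluorobenzonitrile (K2CO3, DMF, 120 °C) should give 4-(5-formyl-2-methoxyphenoxy)benzonitrile F6, which has no acidic hydroxyl. Wittig reaction with 2 (KOtBu, THF) gives 4-{5-[2-(3-bromophenyl)ethenyl]-2-methoxyphenoxy}benzonitrile F7, and DIBAL-H reduction (toluene, −78 °C) followed by aqueous HCl returns to the route at 6.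

Further compounds
F1 | step 7 | {3-[2-(3-{4-[2-(3-benzyloxy-4-hydroxyphenyl)ethyl]phenoxy}-4-methoxyphenyl)ethyl]phenyl}boronic acid | COc1ccc(CCc2cccc(B(O)O)c2)cc1Oc1ccc(CCc2ccc(O)c(OCc3ccccc3)c2)cc1
F2 | step 5 | (4-{5-[2-(3-bromophenyl)ethenyl]-2-methoxyphenoxy}phenyl)methanol | COc1ccc(C=Cc2cccc(Br)c2)cc1Oc1ccc(CO)cc1
F3 | step 5 | (4-{5-[2-(3-bromophenyl)ethenyl]-2-methoxyphenoxy}benzyl)triphenylphosphonium bromide | [Br-].COc1ccc(C=Cc2cccc(Br)c2)cc1Oc1ccc(C[P+](c2ccccc2)(c2ccccc2)c2ccccc2)cc1
F4 | step 5 | 3-(benzyloxy)-4-[(tert-butyldimethylsilyl)oxy]benzaldehyde | O=Cc1ccc(O[Si](C)(C)C(C)(C)C)c(OCc2ccccc2)c1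
F5 | step 5 | tert-butyl{2-(benzyloxy)-4-[2-(4-{5-[2-(3-bromophenyl)ethenyl]-2-methoxyphenoxy}phenyl)ethenyl]phenoxy}dimethylsilane | COc1ccc(C=Cc2cccc(Br)c2)cc1Oc1ccc(C=Cc2ccc(O[Si](C)(C)C(C)(C)C)c(OCc3ccccc3)c2)cc1
F6 | step 1 | 4-(5-formyl-2-methoxyphenoxy)benzonitrile | COc1ccc(C=O)cc1Oc1ccc(C#N)cc1
F7 | step 1 | 4-{5-[2-(3-bromophenyl)ethenyl]-2-methoxyphenoxy}benzonitrile | COc1ccc(C=Cc2cccc(Br)c2)cc1Oc1ccc(C#N)cc1
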